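Everything rests on opening ring B at C6–C7. In the target, C6 is a plain CH2 group on the ring-fusion carbon C5, and C7 is the β-terminus of the conjugated ester C7=C8–C12, so an sp3–sp2 cross-coupling fits this bond. In one pot, 9-BBN adds to an exocyclic C5=C6 methylene from the α face, which sets 5α-H. Palladium then joins the C6 borane to a C7 alkenyl triflate, which closes ring B with the enoate already in position. The precursor is a finished ring A (1α-silyloxy, 3β-chloro, quaternary C4 and C10). Its C10 carries C9 with the C11 dimethyl acetal and an (E)-β-triflyloxyacrylate.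

Key step: step 19

Remark: target numbering is kept for all intermediates (ring A = C1–C5 and C10; ring B = C5–C10; C11 formyl carbon; C12 ester carbon; α = face of 5-H, β = face of the C10 methyl), and the C7 leaving group is taken as triflate because the (E)-enol sulfonate can be made stereoselectively from the ester under basic conditions.

Step 1
Reactants: 1 2-methylcyclohexane-1,3-dione; 2 allyl bromide
Product: 3 2-allyl-2-methylcyclohexane-1,3-dione
Conditions: NaOH (1 M aq), rt
Reagents that add atoms: none
Why: SN2 C-allylation of the dione enolate with a reactive allylic halide creates the prochiral quaternary carbon (future C4), a standard alkylation of 2-substituted cyclic 1,3-diones.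

Step 2
Reactants: 3 2-allyl-2-methylcyclohexane-1,3-dione
Product: 4 (2R,3R)-2-allyl-3-hydroxy-2-methylcyclohexan-1-one
Conditions: (S)-2-methyl-CBS-oxazaborolidine (cat.), catecholborane, toluene, −60 °C; MeOH
Reagents that add atoms: none
Why: Corey–Bakshi–Shibata reduction used as a desymmetrisation: with the quaternary carbon as the large group the (S)-catalyst gives the (R)-carbinol, and since hydride also prefers the carbonyl face next to the small methyl group only one of the two enantiotopic ketones is matched, which fixes C4 and places the 3α-hydroxyl cis to the allyl arm, while catecholborane leaves the terminal alkene alone at this temperature.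

Step 3
Reactants: 4 (2R,3R)-2-allyl-3-hydroxy-2-methylcyclohexan-1-one
Product: 5 (2S,3S)-2-allyl-3-chloro-2-methylcyclohexan-1-one
Conditions: N-chlorosuccinimide, PPh3, THF, 0 °C to rt
Reagents that add atoms: N-chlorosuccinimide, O=C1CCC(=O)N1Cl
Why: Appel-type chlorination: chloride displaces the oxyphosphonium group by SN2 with inversion (3α-OH to 3β-Cl), a reaction known for neopentylic β-hydroxy ketones whose α-carbon is quaternary, so that E1cB loss toward the carbonyl is impossible.

Step 4
Reactants: 5 (2S,3S)-2-allyl-3-chloro-2-methylcyclohexan-1-one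
Product: 7 4α-(2-hydroxyethyl) chloro ketone (configuration as in 5), via keto aldehyde 6 (not isolated)
Conditions: O3, CH2Cl2–MeOH, −78 °C; Me2S, to rt; then NaBH4, −78 °C
Reagents that add atoms: ozone, [O-][O+]=O
Why: Ozonolysis removes the terminal carbon of the allyl arm and borohydride at −78 °C reduces the resulting aldehyde much faster than the hindered ketone (chemoselective hydride reduction), so no stereocentre is touched.

Step 5
Reactants: 7 4α-(2-hydroxyethyl) chloro ketone
Product: 8 4α-(2-tert-butyldimethylsilyloxyethyl) chloro ketone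
Conditions: TBSCl, imidazole, DMF, rt
Reagents that add atoms: tert-butyldimethylsilyl chloride, CC(C)(C)[Si](C)(C)Cl
Why: Standard silylation traps the open hydroxy ketone form and gives an arm that tolerates bases, organolithiums, chromium oxidants, radicals and palladium and is released later by fluoride.

Step 6
Reactants: 8 4α-(2-tert-butyldimethylsilyloxyethyl) chloro ketone
Product: 9 C10-methylated ketone (C10 epimers)
Conditions: LiN(iPr)2, THF, −78 °C; MeI, to −20 °C
Reagents that add atoms: iodomethane, CI
Why: Kinetic enolate alkylation: C10 is the only enolisable position because C4 is quaternary, and the configuration of the new centre is irrelevant since it becomes sp2 in step 7.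

Step 7
Reactants: 9 C10-methylated ketone
Product: 10 ring A enone (C5 ketone, C10=C1, C10 methyl)
Conditions: IBX, 4-methoxypyridine N-oxide, DMSO, 25 °C
Reagents that add atoms: none
Why: IBX dehydrogenation of the ketone through its only possible enol gives the C10=C1 enone at room temperature, mild enough to leave the C3 chloride and the silyl ether intact.

Step 8
Reactants: 10 ring A enone; 11 methyl phenyl sulfone
Product: 12 tertiary allylic alcohol with C5(OH)CH2SO2Ph (C5 epimers)
Conditions: 11, n-BuLi, THF, −78 °C; add 10, −78 °C; AcOH quench at −78 °C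
Reagents that add atoms: none
Why: 1,2-Addition of an α-sulfonyl carbanion (first stage of a Julia-type sequence) to a carbonyl group without α-hydrogen brings in C6 together with the later radical leaving group; the cold acidic quench prevents retro-addition and the new carbinol centre disappears in step 9.

Step 9
Reactants: 12 tertiary allylic alcohol
Product: 13 transposed enone (C1 ketone, C5=C10, C5–CH2SO2Ph)
Conditions: pyridinium chlorochromate C5H5NH[CrO3Cl], 4 Å MS, CH2Cl2, rt
Reagents that add atoms: pyridinium chlorochromate, [O-][Cr](=O)(=O)Cl.c1cc[nH+]cc1 (supplies the C1 oxygen; the C5 oxygen leaves with chromium)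
Why: Babler–Dauben oxidative transposition: the tertiary allylic chromate ester undergoes a [3,3] shift and is oxidised, which moves oxygen to C1 and makes the tetrasubstituted C5=C10 alkene under non-basic conditions that spare the β-chloro ketone.

Step 10
Reactants: 13 transposed enone
Product: 14 1α-allylic alcohol (S at the carbinol carbon)
Conditions: (R)-2-methyl-CBS-oxazaborolidine (0.3 equiv), catecholborane, toluene, −78 °C; MeOH
Reagents that add atoms: none
Why: Corey–Bakshi–Shibata reduction of an α-substituted cyclic enone, a good substrate class: the alkenyl carbon C10 acts as the large group, so the (R)-catalyst delivers hydride to the β face and sets the 1α carbinol against the modest substrate bias for the 1β epimer.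

Step 11
Reactants: 15 methyl 4,4-dimethoxybutanoate
Product: 16 methyl 4-methoxybut-3-enoate (E/Z mixture)
Conditions: TMSOTf, iPr2NEt, CH2Cl2, −20 °C to rt
Reagents that add atoms: none
Why: The silyl triflate activates one methoxy group and the hindered amine removes the adjacent proton (acetal-to-enol-ether elimination), giving the C11–C9–C8–C12 unit as an electron-rich alkene whose geometry is irrelevant.

Step 12
Reactants: 14 1α-allylic alcohol; 16 methyl 4-methoxybut-3-enoate
Product: 17 mixed iodoacetal C1–O–CH(OMe)–CHI–CH2CO2Me (epimers at C11 and C9)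
Conditions: N-iodosuccinimide, CH2Cl2, −40 to 0 °C
Reagents that add atoms: N-iodosuccinimide, O=C1CCC(=O)N1I
Why: Iodoetherification (first half of the Ueno–Stork sequence): iodonium attacks the enol ether far faster than the sulfone-deactivated tetrasubstituted alkene and the 1α-hydroxyl captures the oxocarbenium ion, the centres at C11 and C9 being inconsequential at this stage.

Step 13
Reactants: 17 mixed iodoacetal
Product: 18 cis-fused bicyclic methyl acetal with C5=C6 methylene (C10 methyl β; C9–CH2CO2Me cis to that methyl)
Conditions: (Bu3Sn)2, hν (sunlamp), benzene, 80 °C, 0.01 M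
Reagents that add atoms: none
Why: Ueno–Stork 5-exo-trig radical cyclisation ended by β-scission of the allylic sulfone (SH2′ allyl transfer): the tether on the 1α-oxygen forces the C9 radical onto the α face of C10 (cis-fused bicycle, C10 methyl β), the CH2CO2Me group takes the convex side cis to that methyl group rather than the concave side under C5, which sets C9, and loss of the sulfonyl radical unveils the C5=C6 methylene, the hydride-free ditin chain leaving time for the slow closure.

Step 14
Reactants: 18 bicyclic methyl acetal
Product: 19 1α-hydroxy C11 1,3-dithiane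
Conditions: HS(CH2)3SH, BF3·OEt2, CH2Cl2, −78 to −30 °C
Reagents that add atoms: propane-1,3-dithiol, SCCCS
Why: Lewis-acid transthioacetalisation: the thermodynamic preference for the dithiane opens the cyclic acetal, which must go because a 1α-O–C11 bridge cannot coexist with the trans-decalin, and frees the C1 hydroxyl at a temperature that spares the silyl ether and outruns lactonisation onto C12.

Step 15
Reactants: 19 1α-hydroxy dithiane
Product: 20 1α-triethylsilyl ether
Conditions: TESOTf, 2,6-lutidine, CH2Cl2, −78 °C
Reagents that add atoms: triethylsilyl trifluoromethanesulfonate, CC[Si](CC)(CC)OS(=O)(=O)C(F)(F)F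
Why: Silyl triflate silylation is fast even for the hindered axial alcohol, prevents borinate formation in step 19, and gives a group that leaves with fluoride instead of acid once the sensitive C7=C8/C9 array exists.

Step 16
Reactants: 20 1α-triethylsilyl ether
Product: 21 C11 dimethyl acetal with C9–CH2CO2Me
Conditions: PhI(O2CCF3)2, NaHCO3, MeOH–CH2Cl2, −20 to 0 °C
Reagents that add atoms: methanol, CO
Why: Oxidative dethioacetalisation with hypervalent iodine in methanol converts the dithiane directly into the dimethyl acetal, so no sulfur reaches the palladium step or the later alcohol oxidation, and the buffer protects the silyl ethers.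

Step 17
Reactants: 21 dimethyl acetal ester
Product: 22 α-formyl ester (C7 introduced; largely enolic)
Conditions: LiN(iPr)2 (2.5 equiv), THF, −78 °C; HCO2Me, to 0 °C; AcOH
Reagents that add atoms: methyl formate, COC=O
Why: Crossed Claisen condensation (α-formylation) of the ester enolate, formed at the only acidic position C8, introduces C7, while C9 carries no leaving group β to the enolate and is not deprotonated.

Step 18
Reactants: 22 α-formyl ester
Product: 23 ring A methylene compound with C9 acetal and (E)-β-triflyloxyacrylate arm on C10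
Conditions: PhNTf2, K2CO3, DMF, 0 °C to rt
Reagents that add atoms: N-phenylbis(trifluoromethanesulfonimide), O=S(=O)(N(c1ccccc1)S(=O)(=O)C(F)(F)F)C(F)(F)F
Why: O-Sulfonylation of the dissociated potassium enolate in DMF: without chelation the enolate oxygen lies anti to the ester carbonyl, as in the preparation of (E)-β-alkoxyacrylates from α-formyl esters, so the triflate ends cis to C9.

Step 19
Reactants: 23 ring A methylene compound with (E)-β-triflyloxyacrylate arm
Product: 25 trans-decalin enoate (5α-H; 1α-OTES; 3β-Cl; 4α-CH2CH2OTBS; 9β-CH(OMe)2), via B-alkyl borane 24 (not isolated)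
Conditions: 9-BBN dimer, THF, 25 to 60 °C; then slow addition to Pd(dppf)Cl2 (15 mol %), AsPh3, K3PO4 (3 M aq), DMF, 50 °C, 2 mM
Reagents that add atoms: 9-borabicyclo[3.3.1]nonane, B1C2CCCC1CCC2 (its atoms stay only in 24)
Why: 9-BBN adds syn across the only electron-rich alkene, boron to terminal C6 and hydrogen to C5; zerovalent palladium then inserts into the C7–O bond of the triflate, the base-activated primary alkylborane transmetalates and reductive elimination forges C6–C7 with retention of the alkene geometry. The closest known reaction type is the intramolecular B-alkyl Suzuki–Miyaura coupling of hydroborated terminal alkenes with alkenyl halides or triflates. Ring B closes as a six-membered carbocycle through a seven-membered alkyl(alkenyl)palladacycle, C7 ending inside the ring (endo mode), which only the (E)-triflate allows because it holds the leaving group cis to C9. The new stereocentre C5 is controlled by ring A: in the chair with equatorial chloride the methyl groups on C4 and C10 are both axial and screen the β face, so hydrogen arrives from the α face and the fusion becomes trans. The step needs chemoselectivity (alkene over enol triflate and esters for boron, C–OTf over the secondary C–Cl for palladium), secured by the electron-poor hindered acrylate and the inertness of unactivated alkyl chlorides, and high dilution to favour closure over dimerisation. The acetal keeps C9 non-enolisable under the basic conditions.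

Step 20
Reactants: 25 trans-decalin enoate
Product: 26 diol (1α-OH and 4α-CH2CH2OH) with C11 dimethyl acetal
Conditions: HF·pyridine, pyridine, THF, 0 °C to rt
Reagents that add atoms: none
Why: Fluoride-mediated desilylation removes both silyl groups in one operation under buffered conditions that leave the acetal, the enoate and the chloride untouched, and the freed 1α-hydroxyl cannot reach C11 or C12 in the rigid trans-decalin.

Step 21
Reactants: 26 diol; 27 1-(triphenylphosphoranylidene)propan-2-one
Product: 29 (E)-enone acetal (4α-CH2CH=CHCOCH3), via arm aldehyde 28 (not isolated)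
Conditions: TEMPO (cat.), PhI(OAc)2, CH2Cl2, rt; then 27, rt to 40 °C
Reagents that add atoms: none
Why: Nitroxyl-catalysed oxidation is selective for the primary alcohol over the hindered axial C1 hydroxyl and the stabilised ylide then gives the (E)-enone in the same flask (tandem oxidation–Wittig olefination).

Step 22
Reactants: 29 (E)-enone acetal
Product: 30 tertiary allylic alcohol with C11 dimethyl acetal
Conditions: MeMgBr (3 equiv), CeCl3 (anhydrous), THF, −78 °C
Reagents that add atoms: methylmagnesium bromide, C[Mg]Br
Why: Organocerium 1,2-addition: the weakly basic methylcerium reagent attacks the methyl ketone much faster than the hindered conjugated ester and avoids enolisation and 1,4-addition, one extra equivalent being consumed by the C1 hydroxyl.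

Step 23
Reactants: 30 tertiary allylic alcohol acetal
Product: 31 CNP0167913.1 (target)
Conditions: PPTS (cat.), acetone–H2O (10:1), rt
Reagents that add atoms: water, O
Why: Mild acid-catalysed acetal hydrolysis as the last step: water captures the oxocarbenium ion without touching the C9–H bond, so the 9β-formyl group is released with retention, and the weak acid does not ionise the tertiary allylic alcohol.

Compound list
1 | 2-methylcyclohexane-1,3-dione | CC1C(=O)CCCC1=O | starting material
2 | allyl bromide | C=CCBr | starting material
3 | 2-allyl-2-methylcyclohexane-1,3-dione | C=CCC1(C)C(=O)CCCC1=O | intermediate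
4 | (2R,3R)-2-allyl-3-hydroxy-2-methylcyclohexan-1-one (C5 ketone, 3α-OH cis to 4α-allyl, 4β-Me) | O=C1[C@](C)(CC=C)[C@H](O)CCC1 | intermediate
5 | (2S,3S)-2-allyl-3-chloro-2-methylcyclohexan-1-one (3β-Cl trans to allyl) | O=C1[C@](C)(CC=C)[C@@H](Cl)CCC1 | intermediate
6 | keto aldehyde, 4α-(2-oxoethyl) analogue of 5 | O=C1[C@](C)(CC=O)[C@@H](Cl)CCC1 | intermediate
7 | 4α-(2-hydroxyethyl) chloro ketone | O=C1[C@](C)(CCO)[C@@H](Cl)CCC1 | intermediate
8 | 4α-(2-tert-butyldimethylsilyloxyethyl) chloro ketone | O=C1[C@](C)(CCO[Si](C)(C)C(C)(C)C)[C@@H](Cl)CCC1 | intermediate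
9 | C10-methylated ketone, C10 epimers | O=C1[C@](C)(CCO[Si](C)(C)C(C)(C)C)[C@@H](Cl)CCC1C | intermediate
10 | ring A enone, C5 ketone, C10=C1, C10 methyl | O=C1[C@](C)(CCO[Si](C)(C)C(C)(C)C)[C@@H](Cl)CC=C1C | intermediate
11 | methyl phenyl sulfone | CS(=O)(=O)c1ccccc1 | starting material
12 | tertiary allylic alcohol, C5(OH)CH2SO2Ph, C5 epimers | OC1(CS(=O)(=O)c2ccccc2)[C@](C)(CCO[Si](C)(C)C(C)(C)C)[C@@H](Cl)CC=C1C | intermediate
13 | transposed enone, C1 ketone, C5=C10, C5–CH2SO2Ph | O=S(=O)(c1ccccc1)CC2=C(C)C(=O)C[C@H](Cl)[C@@]2(C)CCO[Si](C)(C)C(C)(C)C | intermediate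
14 | 1α-allylic alcohol (S carbinol), 3β-Cl, 4β-Me | O=S(=O)(c1ccccc1)CC2=C(C)[C@@H](O)C[C@H](Cl)[C@@]2(C)CCO[Si](C)(C)C(C)(C)C | intermediate
15 | methyl 4,4-dimethoxybutanoate | COC(CCC(=O)OC)OC | starting material
16 | methyl 4-methoxybut-3-enoate, E/Z mixture | COC=CCC(=O)OC | intermediate
17 | mixed iodoacetal on the 1α-oxygen, epimers at C11 and C9 | O=S(=O)(c1ccccc1)CC2=C(C)[C@@H](OC(OC)C(I)CC(=O)OC)C[C@H](Cl)[C@@]2(C)CCO[Si](C)(C)C(C)(C)C | intermediate
18 | cis-fused bicyclic methyl acetal, C5=C6 methylene, C10 methyl β, C9–CH2CO2Me cis to it, C11 anomers | C=C1[C@](C)(CCO[Si](C)(C)C(C)(C)C)[C@@H](Cl)C[C@@H]2OC(OC)[C@@H](CC(=O)OC)[C@]12C | intermediate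
19 | 1α-hydroxy C11 1,3-dithiane | C=C1[C@](C)(CCO[Si](C)(C)C(C)(C)C)[C@@H](Cl)C[C@H](O)[C@]1(C)[C@@H](C2SCCCS2)CC(=O)OC | intermediate
20 | 1α-triethylsilyl ether of 19 | C=C1[C@](C)(CCO[Si](C)(C)C(C)(C)C)[C@@H](Cl)C[C@H](O[Si](CC)(CC)CC)[C@]1(C)[C@@H](C2SCCCS2)CC(=O)OC | intermediate
21 | C11 dimethyl acetal with C9–CH2CO2Me | C=C1[C@](C)(CCO[Si](C)(C)C(C)(C)C)[C@@H](Cl)C[C@H](O[Si](CC)(CC)CC)[C@]1(C)[C@@H](C(OC)OC)CC(=O)OC | intermediate
22 | α-formyl ester, C8 undefined, largely enolic | C=C1[C@](C)(CCO[Si](C)(C)C(C)(C)C)[C@@H](Cl)C[C@H](O[Si](CC)(CC)CC)[C@]1(C)[C@@H](C(OC)OC)C(C=O)C(=O)OC | intermediate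
23 | key-step precursor: ring A methylene compound with C9 acetal and (E)-β-triflyloxyacrylate arm on C10 | C=C1[C@](C)(CCO[Si](C)(C)C(C)(C)C)[C@@H](Cl)C[C@H](O[Si](CC)(CC)CC)[C@]1(C)[C@@H](C(OC)OC)/C(C(=O)OC)=C\OS(=O)(=O)C(F)(F)F | intermediate
24 | C6 B-alkyl-9-BBN borane, 5α-H | C(B1C2CCCC1CCC2)[C@H]3[C@](C)(CCO[Si](C)(C)C(C)(C)C)[C@@H](Cl)C[C@H](O[Si](CC)(CC)CC)[C@]3(C)[C@@H](C(OC)OC)/C(C(=O)OC)=C\OS(=O)(=O)C(F)(F)F | intermediate
25 | key-step product: trans-decalin enoate, C11 dimethyl acetal, 1α-OTES, 4α-CH2CH2OTBS | COC(=O)C1=CC[C@H]2[C@](C)(CCO[Si](C)(C)C(C)(C)C)[C@@H](Cl)C[C@H](O[Si](CC)(CC)CC)[C@]2(C)[C@H]1C(OC)OC | intermediate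
26 | diol, 1α-OH and 4α-CH2CH2OH | COC(=O)C1=CC[C@H]2[C@](C)(CCO)[C@@H](Cl)C[C@H](O)[C@]2(C)[C@H]1C(OC)OC | intermediate
27 | 1-(triphenylphosphoranylidene)propan-2-one | CC(=O)C=P(c1ccccc1)(c1ccccc1)c1ccccc1 | starting material
28 | arm aldehyde, 4α-CH2CHO | COC(=O)C1=CC[C@H]2[C@](C)(CC=O)[C@@H](Cl)C[C@H](O)[C@]2(C)[C@H]1C(OC)OC | intermediate
29 | (E)-enone acetal | COC(=O)C1=CC[C@H]2[C@](C)(C/C=C/C(C)=O)[C@@H](Cl)C[C@H](O)[C@]2(C)[C@H]1C(OC)OC | intermediate
30 | tertiary allylic alcohol with C11 dimethyl acetal | COC(=O)C1=CC[C@H]2[C@](C)(C/C=C/C(C)(C)O)[C@@H](Cl)C[C@H](O)[C@]2(C)[C@H]1C(OC)OC | intermediate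
31 | CNP0167913.1 | COC(=O)C1=CC[C@H]2[C@](C)(C/C=C/C(C)(C)O)[C@@H](Cl)C[C@H](O)[C@]2(C)[C@H]1C=O | target

Total step count: 23. Longest linear sequence: 22 steps (steps 1–10 and 12–23, from 1).

Steps most likely to fail

Step 19. Several things may go wrong here:
- Hydroboration of a methylene group flanked by two quaternary carbons may be sluggish.
- α-Face selectivity may erode.
- Transmetalation may be slow enough for protodeboronation to compete.

The fallback separates the two events and replaces boron by zinc. It sets out from 23. The smaller BH3·SMe2 (THF, 0 °C) followed by trimethylamine N-oxide gives the primary alcohol F1, at which stage C5 epimers can be separated. I2, PPh3 and imidazole give the primary iodide F2. Zn dust with LiCl inserts to give the alkylzinc iodide F3. Pd(PPh3)4 in THF under high dilution closes ring B by an intramolecular Negishi coupling, returning to the route at 25.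

Step 13. The secondary radical may close slowly onto the tetrasubstituted alkene, so that decomposition of the β-iodo ester competes, or convex/concave selection at C9 may be poor. The fallback makes C10–C9 with an unsubstituted primary radical and sets C9 afterwards by enolate alkylation. It sets out from 14.
- Ethyl vinyl ether and N-bromosuccinimide give the bromoacetal F4, which closes under the same ditin conditions to the bicyclic ethyl acetal F5.
- PPTS in wet acetone gives the lactol F6, and TEMPO/PhI(OAc)2 gives the cis-fused γ-lactone F7.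
- LiN(iPr)2 and methyl bromoacetate alkylate the enolate on its convex face to give the lactone ester F8.
- Disiamylborane, which reduces γ-lactones but not esters, gives the lactol ester F9.
- PPTS in methanol returns to the route at 18.

Step 23. The hindered acetal may hydrolyse slowly. This would give time for acid-induced enolisation of the released β,γ-unsaturated aldehyde (epimerisation at C9, migration of the alkene into conjugation) or for ionisation of the tertiary allylic alcohol. The fallback avoids Brønsted acid. It sets out from 30. TESOTf and 2,6-lutidine (CH2Cl2, 0 °C) convert the acetal into a lutidinium salt, which water hydrolyses under weakly basic conditions while both hydroxyls are silylated. This gives the bis(triethylsilyl) ether aldehyde F10. Buffered HF·pyridine then returns to the route at 31.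

Further compounds
F1 | step 19 | C6 primary alcohol from 23, 5α-H | OC[C@H]1[C@](C)(CCO[Si](C)(C)C(C)(C)C)[C@@H](Cl)C[C@H](O[Si](CC)(CC)CC)[C@]1(C)[C@@H](C(OC)OC)/C(C(=O)OC)=C\OS(=O)(=O)C(F)(F)F
F2 | step 19 | C6 primary iodide | IC[C@H]1[C@](C)(CCO[Si](C)(C)C(C)(C)C)[C@@H](Cl)C[C@H](O[Si](CC)(CC)CC)[C@]1(C)[C@@H](C(OC)OC)/C(C(=O)OC)=C\OS(=O)(=O)C(F)(F)F
F3 | step 19 | C6 alkylzinc iodide | I[Zn]C[C@H]1[C@](C)(CCO[Si](C)(C)C(C)(C)C)[C@@H](Cl)C[C@H](O[Si](CC)(CC)CC)[C@]1(C)[C@@H](C(OC)OC)/C(C(=O)OC)=C\OS(=O)(=O)C(F)(F)F
F4 | step 13 | bromoacetal of 14 with ethyl vinyl ether | O=S(=O)(c1ccccc1)CC2=C(C)[C@@H](OC(OCC)CBr)C[C@H](Cl)[C@@]2(C)CCO[Si](C)(C)C(C)(C)C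
F5 | step 13 | bicyclic ethyl acetal, C9H2, C5=C6 methylene | C=C1[C@](C)(CCO[Si](C)(C)C(C)(C)C)[C@@H](Cl)C[C@@H]2OC(OCC)C[C@]12C
F6 | step 13 | bicyclic lactol | C=C1[C@](C)(CCO[Si](C)(C)C(C)(C)C)[C@@H](Cl)C[C@@H]2OC(O)C[C@]12C
F7 | step 13 | cis-fused γ-lactone (C11 carbonyl, 1α-oxygen) | C=C1[C@](C)(CCO[Si](C)(C)C(C)(C)C)[C@@H](Cl)C[C@@H]2OC(=O)C[C@]12C
F8 | step 13 | C9-alkylated lactone ester, CH2CO2Me cis to the C10 methyl | C=C1[C@](C)(CCO[Si](C)(C)C(C)(C)C)[C@@H](Cl)C[C@@H]2OC(=O)[C@@H](CC(=O)OC)[C@]12C
F9 | step 13 | lactol ester | C=C1[C@](C)(CCO[Si](C)(C)C(C)(C)C)[C@@H](Cl)C[C@@H]2OC(O)[C@@H](CC(=O)OC)[C@]12C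
F10 | step 23 | bis(triethylsilyl) ether of 31 | COC(=O)C1=CC[C@H]2[C@](C)(C/C=C/C(C)(C)O[Si](CC)(CC)CC)[C@@H](Cl)C[C@H](O[Si](CC)(CC)CC)[C@]2(C)[C@H]1C=O
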